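The route rests on cutting the interflavan bond between C4 of the upper pyran ring C and C8 of ring D. The feature used is that C4 is a diarylmethine carbon bonded to C4a, para to the C7 oxygen of ring A, and that the C2 aryl, C3 hydroxyl and C4 aryl groups are all trans. Ring C can therefore be flattened to a 7-oxygenated flavylium ion. In one operation a chiral acid closes O1–C2 of an open-chain 2-hydroxychalcone, ionises it, and lets C8 of penta-O-benzylepigallocatechin attack C4, which sets that stereocentre. Hydroboration of the resulting C2=C3 enol ether, anti to the new aryl group, relays C4 to C3 and C2; hydrogenolysis finishes.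

Key step: step 4

Numbering: flavan numbering is used. The upper unit has rings A (benzo), B (2-aryl) and C (pyran); ring D is the benzo ring of the lower unit. The target is 2R,3S,4S in the upper unit (2,3-trans-3,4-trans) and 2R,3R in the lower unit.

Assumption: which face of the flavylium ion a given antipode of the acid leaves open cannot be predicted for this nucleophile. The route is written with the (R)-acid, and the (S)-acid replaces it if a test run shows it to be the matched one.

Step 1
Reactants: 1 3',4',5'-trihydroxyacetophenone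
Product: 2 3',4',5'-tris(benzyloxy)acetophenone
Conditions: BnBr (3.5 equiv), K2CO3 (4 equiv), DMF, N2, 60 °C
Reagents that add atoms: benzyl bromide, BrCc1ccccc1
Why: Williamson ether synthesis in which K2CO3 deprotonates only the three acidic phenols, benzyl bromide is a fast SN2 partner, the methyl ketone is not enolised by carbonate, and exclusion of air keeps the pyrogallol ring from autoxidising.

Step 2
Reactants: 2 3',4',5'-tris(benzyloxy)acetophenone; 3 4-benzyloxy-2-hydroxybenzaldehyde
Product: 4 (E)-3-(4-benzyloxy-2-hydroxyphenyl)-1-[3,4,5-tris(benzyloxy)phenyl]prop-2-en-1-one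
Conditions: aq KOH (50 %, 10 equiv), EtOH/THF, N2, rt to 40 °C, 48 h; then AcOH to pH 5-6, 0 °C
Reagents that add atoms: none
Why: Claisen-Schmidt aldol condensation in which the ketone enolate adds to the non-enolisable aldehyde and E1cB loss of water gives the conjugated E-enone, the concentrated base and long reaction time offsetting the deactivation of the aldehyde by its ortho phenoxide, while the weakly acidic quench avoids premature ring closure.

Step 3
Reactants: 5 (-)-epigallocatechin (2R,3R)
Product: 6 (2R,3R)-5,7,3',4',5'-penta-O-benzylepigallocatechin (3-OH free)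
Conditions: BnBr (5.5 equiv), K2CO3 (6 equiv), degassed DMF, Ar, 0 °C to rt
Reagents that add atoms: benzyl bromide, BrCc1ccccc1
Why: Williamson ether synthesis made phenol-selective by the acidity gap between the five phenols and the secondary C3 alcohol, which carbonate does not deprotonate; low temperature and degassed solvent curb C-benzylation at C6 or C8, pyrogallol oxidation and base-induced epimerisation at C2, so both stereocentres of 5 should pass unchanged into 6.

Step 4
Reactants: 4 (E)-2-hydroxychalcone; 6 penta-O-benzylepigallocatechin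
Product: 10 (4S)-nona-O-benzyl flav-2-ene dimer [7-benzyloxy-2-(3,4,5-tribenzyloxyphenyl)-4H-chromene joined through C4 to C8 of 6], via Z-chalcone 7 (not isolated), via hemiketal 8 (not isolated), via flavylium ion 9 (not isolated)
Conditions: (R)-3,3'-bis(2,4,6-triisopropylphenyl)-1,1'-binaphthyl-2,2'-diyl N-triflylphosphoramide (10 mol %), 6 (1.5 equiv), powdered 4 Å MS, toluene, Ar, dark, 30 °C
Reagents that add atoms: none
Why: Proposed new method: the strong chiral acid protonates the enone of 4, and because the resulting cation is delocalised onto both oxygens of ring A the Cα-Cβ bond loses double-bond character and rotates to Z-chalcone 7, the only geometry in which the phenol reaches the carbonyl carbon; 6-exo-trig addition then closes ring C (O1-C2) as hemiketal 8, and loss of water to the sieves leaves flavylium ion 9 paired with the chiral phosphoramide anion. C8 of ring D attacks C4 of 9 within this contact ion pair and rearomatisation returns the proton to the anion, so that the cation exists only at catalyst level, which keeps hydride transfer from the C4-H of 10 to 9 in check. In type the nearest precedents are the BINOL phosphoric acid catalysed union of 2-hydroxychalcones with indoles or 2-naphthols (conjugate Friedel-Crafts alkylation, then dehydrative ring closure to 4-aryl-4H-chromenes) and the spontaneous uptake of phloroglucinol or catechin at C4 of preformed flavylium salts; a triether arene and a nucleophile that is itself chiral have not been tried, hence the choice of the more acidic N-triflylphosphoramide, which can hold a fully ionised pair. C4, the only new stereocentre, is set (S) by the anion, whose 2,4,6-triisopropylphenyl walls cover one face of the flat cation and whose P=O or S=O oxygen can accept a hydrogen bond from the free 3-OH of 6, the sole donor in the nucleophile; the remote centres of 6 only make the two antipodes of the acid a matched and a mismatched case. Attack at C4 and not C2 follows from the aryl group on C2 and from the reversibility of any addition there, C8 is preferred over C6 as in other electrophilic substitutions of 5,7-di-O-benzylflavan-3-ols, and the excess of 6 suppresses a second arylation at C6 of 10. Since O7 and O1, the two oxygens flanking C8, both carry carbon, 10 cannot fold into a bicyclic ketal and stays the enol ether that step 5 needs.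

Step 5
Reactants: 10 (4S)-nona-O-benzyl flav-2-ene dimer
Product: 12 nona-O-benzyl-robinetinidol-(4α→8)-epigallocatechin (upper unit 2R,3S,4S; lower unit 2R,3R), via C3-borane 11 (not isolated)
Conditions: BH3·SMe2 (4 equiv), THF, 0 °C to rt; then NaBO3·4H2O, THF/H2O, 0 °C to rt
Reagents that add atoms: borane-dimethyl sulfide, C[S+](C)[BH3-] (boron of 11, hydrogen at C2 of 12); sodium perborate, [Na+].[O-]OB=O (oxygen at C3 of 12)
Why: Hydroboration-oxidation of a cyclic enol ether, a reaction type known to turn flav-2-enes into 2,3-trans-flavan-3-ols: the oxygen and the aryl group on C2 both send boron to C3, the four-centre syn addition takes place on the face opposite the pseudoaxial C4 aryl group so that H at C2 and B at C3 both end trans to it, oxidation retains the C3 configuration, the extra borane covers the lower 3-OH (whose alkoxyborane is too poor a hydroborating agent to deliver hydride from the wrong face), and mild perborate limits β-elimination of boron with the C2-O1 aryloxide.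

Step 6
Reactants: 12 nona-O-benzyl-robinetinidol-(4α→8)-epigallocatechin
Product: 13 robinetinidol-(4α→8)-epigallocatechin (target)
Conditions: H2 (1 atm), Pd(OH)2/C, THF/MeOH/H2O, rt; filtration under Ar, freeze-drying
Reagents that add atoms: none
Why: Heterogeneous catalytic hydrogenolysis cleaves the nine O-benzyl bonds under conditions that are standard for benzylated flavan-3-ol dimers and that leave the cyclic C2-O1 benzylic ethers, the C4-C8 bond and all five stereocentres untouched, air being excluded during isolation because both pyrogallol rings oxidise easily.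

Compound list
1 | 3',4',5'-trihydroxyacetophenone | CC(=O)c1cc(O)c(O)c(O)c1 | starting material
2 | 3',4',5'-tris(benzyloxy)acetophenone | CC(=O)c1cc(OCc2ccccc2)c(OCc2ccccc2)c(OCc2ccccc2)c1 | intermediate
3 | 4-benzyloxy-2-hydroxybenzaldehyde | O=Cc1ccc(OCc2ccccc2)cc1O | starting material
4 | (E)-3-(4-benzyloxy-2-hydroxyphenyl)-1-[3,4,5-tris(benzyloxy)phenyl]prop-2-en-1-one | O=C(/C=C/c1ccc(OCc2ccccc2)cc1O)c1cc(OCc2ccccc2)c(OCc2ccccc2)c(OCc2ccccc2)c1 | intermediate
5 | (-)-epigallocatechin, 2R,3R | Oc1cc(O)c2c(c1)O[C@H](c1cc(O)c(O)c(O)c1)[C@H](O)C2 | starting material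
6 | (2R,3R)-5,7,3',4',5'-penta-O-benzylepigallocatechin, 3-OH free | c1ccccc1COc1cc(OCc3ccccc3)c2c(c1)O[C@H](c1cc(OCc3ccccc3)c(OCc3ccccc3)c(OCc3ccccc3)c1)[C@H](O)C2 | intermediate
7 | (Z)-isomer of chalcone 4 | O=C(/C=C\c1ccc(OCc2ccccc2)cc1O)c1cc(OCc2ccccc2)c(OCc2ccccc2)c(OCc2ccccc2)c1 | intermediate
8 | 7-benzyloxy-2-[3,4,5-tris(benzyloxy)phenyl]-2H-chromen-2-ol (racemic hemiketal) | OC1(c2cc(OCc3ccccc3)c(OCc3ccccc3)c(OCc3ccccc3)c2)C=Cc2ccc(OCc3ccccc3)cc2O1 | intermediate
9 | 7-benzyloxy-2-[3,4,5-tris(benzyloxy)phenyl]chromenylium (flavylium) ion, counterion the catalyst anion | c1ccccc1COc1ccc2ccc(-c3cc(OCc4ccccc4)c(OCc4ccccc4)c(OCc4ccccc4)c3)[o+]c2c1 | intermediate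
10 | (4S)-7-benzyloxy-4-[(2R,3R)-5,7-bis(benzyloxy)-3-hydroxy-2-(3,4,5-tris(benzyloxy)phenyl)chroman-8-yl]-2-[3,4,5-tris(benzyloxy)phenyl]-4H-chromene | C(c1ccccc1)Oc1ccc2c(c1)OC(c1cc(OCc3ccccc3)c(OCc3ccccc3)c(OCc3ccccc3)c1)=C[C@@H]2c1c(OCc3ccccc3)cc(OCc3ccccc3)c2c1O[C@H](c1cc(OCc3ccccc3)c(OCc3ccccc3)c(OCc3ccccc3)c1)[C@H](O)C2 | intermediate
11 | 2,3-trans-3,4-trans flavan with BH2 on upper C3 and O-BH2 on lower C3 | C(c1ccccc1)Oc1ccc2c(c1)O[C@H](c1cc(OCc3ccccc3)c(OCc3ccccc3)c(OCc3ccccc3)c1)[C@@H](B)[C@@H]2c1c(OCc3ccccc3)cc(OCc3ccccc3)c2c1O[C@H](c1cc(OCc3ccccc3)c(OCc3ccccc3)c(OCc3ccccc3)c1)[C@H](OB)C2 | intermediate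
12 | nona-O-benzyl-robinetinidol-(4α→8)-epigallocatechin, upper 2R,3S,4S, lower 2R,3R | C(c1ccccc1)Oc1ccc2c(c1)O[C@H](c1cc(OCc3ccccc3)c(OCc3ccccc3)c(OCc3ccccc3)c1)[C@@H](O)[C@@H]2c1c(OCc3ccccc3)cc(OCc3ccccc3)c2c1O[C@H](c1cc(OCc3ccccc3)c(OCc3ccccc3)c(OCc3ccccc3)c1)[C@H](O)C2 | intermediate
13 | robinetinidol-(4α→8)-epigallocatechin, upper 2R,3S,4S, lower 2R,3R | Oc1ccc2c(c1)O[C@H](c1cc(O)c(O)c(O)c1)[C@@H](O)[C@@H]2c1c(O)cc(O)c2c1O[C@H](c1cc(O)c(O)c(O)c1)[C@H](O)C2 | target

Total step count: 6. Longest linear sequence: 5 steps (steps 1, 2, 4, 5, 6; step 3 runs in parallel).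

Steps most likely to fail

Step 4 (new method).
- **What may go wrong:** The E-to-Z isomerisation, or attack by a weakly nucleophilic triether arene, may be too slow for turnover. The ion pair may distinguish the two faces of C4 poorly against the bias of the chiral nucleophile. Retro-Friedel-Crafts cleavage may erode a kinetic preference, and part of the attack may go through C6. Poor facial selectivity alone is tolerable, because the C4 epimers are diastereomers and can be separated.
- **Fallback:** It uses known chemistry, sets out from 6 and returns at 12, so it replaces steps 4 and 5 together. Purchased (2R,3R)-dihydrorobinetin F1 is benzylated on its four phenols (BnBr, K2CO3, DMF, Ar, rt) to 7,3',4',5'-tetra-O-benzyldihydrorobinetin F2. NaBH4 (THF/EtOH, 0 °C) reduces the C4 ketone to the 2,3-trans-3,4-trans tetra-O-benzylflavan-3,4-diol F3. TiCl4 (CH2Cl2, 0 °C) then ionises the C4 hydroxyl of F3 in the presence of an excess of 6. The benzylic cation, stabilised by the para C7 oxygen, is taken by C8 of ring D anti to the C3 hydroxyl. This is the established Lewis acid route to benzylated 4α→8 dimers with a 2,3-trans upper unit, and upper C2 and C3 then come from the chiral pool.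

Step 5.
- **What may go wrong:** Boron on C3 lies anti-periplanar to the C2-O1 aryloxide, so β-elimination could open ring C. Addition to the hindered trisubstituted enol ether may be slow, and facial selectivity may be incomplete.
- **Fallback:** It sets out from 10 and returns at 12. Upjohn dihydroxylation (OsO4 cat., NMO, acetone/THF/H2O) oxidises the enol ether on the face anti to the C4 aryl group. This gives the nona-O-benzyl 2-hydroxyflavan-3-ol hemiketal F4, with C3-O already trans to C4. Et3SiH with BF3·OEt2 (CH2Cl2, -40 °C) then removes the C2 hydroxyl through the 2-aryl oxocarbenium ion. Hydride arrives axially, opposite the C4 aryl group, and leaves the C2 aryl equatorial and trans to the 3-OH, as in the reduction of aryl lactols to equatorial C-aryl glycosides.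

Step 2.
- **What may go wrong:** The phenoxide formed from 3 deactivates the aldehyde, and the lipophilic ketone dissolves poorly. The aldol addition may therefore stall, or self-condensation of the ketone may compete.
- **Fallback:** It sets out from 3 and returns at 4. The phenol is masked (MOMCl, i-Pr2NEt, CH2Cl2) as 4-benzyloxy-2-(methoxymethoxy)benzaldehyde F5. The now neutral aldehyde condenses with 2 (KOH, EtOH/THF, rt) to the 2-O-methoxymethyl chalcone F6. The acetal is then removed (HCl, MeOH/THF, 45 °C), and buffering with aqueous NaOAc returns any ring-closed material to the open chalcone 4.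

Further compounds
F1 | step 4 | (2R,3R)-dihydrorobinetin (purchased) | Oc1ccc2c(c1)O[C@H](c1cc(O)c(O)c(O)c1)[C@@H](O)C2=O
F2 | step 4 | (2R,3R)-7,3',4',5'-tetra-O-benzyldihydrorobinetin | C(c1ccccc1)Oc1ccc2c(c1)O[C@H](c1cc(OCc3ccccc3)c(OCc3ccccc3)c(OCc3ccccc3)c1)[C@@H](O)C2=O
F3 | step 4 | (2R,3S,4R)-7,3',4',5'-tetra-O-benzylflavan-3,4-diol | C(c1ccccc1)Oc1ccc2c(c1)O[C@H](c1cc(OCc3ccccc3)c(OCc3ccccc3)c(OCc3ccccc3)c1)[C@@H](O)[C@@H]2O
F4 | step 5 | nona-O-benzyl 2-hydroxyflavan-3-ol hemiketal of the dimer (2-OH cis to 3-OH as first formed, both anti to the C4 aryl) | C(c1ccccc1)Oc1ccc2c(c1)O[C@](O)(c1cc(OCc3ccccc3)c(OCc3ccccc3)c(OCc3ccccc3)c1)[C@@H](O)[C@@H]2c1c(OCc3ccccc3)cc(OCc3ccccc3)c2c1O[C@H](c1cc(OCc3ccccc3)c(OCc3ccccc3)c(OCc3ccccc3)c1)[C@H](O)C2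
F5 | step 2 | 4-benzyloxy-2-(methoxymethoxy)benzaldehyde | O=Cc1ccc(OCc2ccccc2)cc1OCOC
F6 | step 2 | (E)-3-[4-benzyloxy-2-(methoxymethoxy)phenyl]-1-[3,4,5-tris(benzyloxy)phenyl]prop-2-en-1-one | O=C(/C=C/c1ccc(OCc2ccccc2)cc1OCOC)c1cc(OCc2ccccc2)c(OCc2ccccc2)c(OCc2ccccc2)c1
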